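**Plan**

- Retrosynthesis: the seven O–methyl bonds are cut last. Ring C is then cut at its C6–O bond and its C1–C(=O) bond in one aryne/carboxylic acid insertion. Next come the ring B–ring C biaryl bond (Suzuki–Miyaura), the ring A aryl–carbonyl bond (aryllithium on a Weinreb amide) and the aryl–chain bonds of rings B and D (Friedel–Crafts acylation of veratrole with the azelaic half ester).
- Enabling feature: the ketone carbon C1 of ring C lies between the oxygens at C2 and C6. A C6–C1 aryne next to the C2 methoxy group can therefore take the C6 oxygen and the C1 acyl group from a single carboxylic acid.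
- Forward: one arylnonanoate ester serves twice. Hydrolysed, it is the ring D acid. Brominated, joined to ring A and borylated, it is the ring B–ring A boronate. Ring C is built from 4-bromo-3-methoxyphenol as a bromo silyl triflate and coupled to ring B. The aryne insertion then attaches the ring D quarter, and BBr3 frees the phenols.
- No ring is formed in the route; all four benzene rings are bought.
- Stereochemistry: the target has no stereocentre.

Key step: step 12

Remark: the ring B–ring C axis carries only two ortho substituents, so it is taken as freely rotating and needs no control.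

**Route**

Step 1
Reactants: 1 azelaic acid monomethyl ester; 2 veratrole
Product: 4 methyl 9-(3,4-dimethoxyphenyl)-9-oxononanoate, via methyl 9-chloro-9-oxononanoate 3 (not isolated)
Conditions: (COCl)2, cat. DMF, CH2Cl2, 0 °C to rt; then 2, AlCl3, CH2Cl2, 0 °C to rt; aq HCl work-up
Reagents that add atoms: none
Why: Friedel–Crafts acylation, in which the half-ester acid chloride made with oxalyl chloride acylates veratrole para to a methoxy group, its usual site, giving the 3,4-dimethoxyphenyl ketone with the nine-carbon chain in place.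

Step 2
Reactants: 4 methyl 9-(3,4-dimethoxyphenyl)-9-oxononanoate
Product: 5 methyl 9-(3,4-dimethoxyphenyl)nonanoate
Conditions: Et3SiH, CF3CO2H, rt
Reagents that add atoms: none
Why: Ionic hydrogenation, in which the benzylic cation stabilised by the para methoxy group is reduced twice by the silane, taking the aryl ketone to the methylene while the ester is untouched.

Step 3
Reactants: 5 methyl 9-(3,4-dimethoxyphenyl)nonanoate
Product: 6 9-(3,4-dimethoxyphenyl)nonanoic acid
Conditions: LiOH, THF/MeOH/H2O, rt; then aq HCl
Reagents that add atoms: lithium hydroxide, [Li+].[OH-]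
Why: Saponification of the methyl ester gives the free acid that serves as oxygen and acyl donor in the key step.

Step 4
Reactants: 5 methyl 9-(3,4-dimethoxyphenyl)nonanoate
Product: 7 methyl 9-(2-bromo-4,5-dimethoxyphenyl)nonanoate
Conditions: N-bromosuccinimide, MeCN, 0 °C to rt, dark
Reagents that add atoms: N-bromosuccinimide, O=C1CCC(=O)N1Br
Why: Electrophilic aromatic bromination of a 4-alkylveratrole goes to the position para to a methoxy group and ortho to the chain, giving the 2-bromo-4,5-dimethoxyphenyl pattern of ring B before the more reactive ring A is present.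

Step 5
Reactants: 7 methyl 9-(2-bromo-4,5-dimethoxyphenyl)nonanoate
Product: 8 9-(2-bromo-4,5-dimethoxyphenyl)-N-methoxy-N-methylnonanamide
Conditions: MeNH(OMe)·HCl, i-PrMgCl, THF, −20 °C to 0 °C; aq NH4Cl
Reagents that add atoms: N,O-dimethylhydroxylamine hydrochloride, CNOC.Cl
Why: Direct aminolysis of the methyl ester by the chloromagnesium amide of N,O-dimethylhydroxylamine gives the Weinreb amide, and at this temperature i-PrMgCl does not exchange with the electron-rich aryl bromide.

Step 6
Reactants: 8 9-(2-bromo-4,5-dimethoxyphenyl)-N-methoxy-N-methylnonanamide; 9 1,3-dimethoxybenzene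
Product: 11 9-(2-bromo-4,5-dimethoxyphenyl)-1-(2,6-dimethoxyphenyl)nonan-1-one, via 2,6-dimethoxyphenyllithium 10 (not isolated)
Conditions: 9 (slight excess over base), n-BuLi, THF, 0 °C to rt; then 8, −78 °C to 0 °C; aq NH4Cl
Reagents that add atoms: none
Why: Weinreb ketone synthesis, in which 1,3-dimethoxybenzene is lithiated between its two methoxy groups (directed ortho-metalation) and the stabilised aryllithium adds once to the amide through a chelated tetrahedral intermediate without bromine–lithium exchange at the aryl bromide, provided no n-BuLi is left.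

Step 7
Reactants: 11 9-(2-bromo-4,5-dimethoxyphenyl)-1-(2,6-dimethoxyphenyl)nonan-1-one
Product: 12 9-[4,5-dimethoxy-2-(4,4,5,5-tetramethyl-1,3,2-dioxaborolan-2-yl)phenyl]-1-(2,6-dimethoxyphenyl)nonan-1-one
Conditions: bis(pinacolato)diboron, Pd(dppf)Cl2 (cat.), KOAc, 1,4-dioxane, 90 °C
Reagents that add atoms: bis(pinacolato)diboron, CC1(C)OB(OC1(C)C)B1OC(C)(C)C(C)(C)O1
Why: Miyaura borylation converts the aryl bromide into the pinacol boronate under acetate base, which leaves the hindered ketone and the methyl ethers alone.

Step 8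
Reactants: 13 4-bromo-3-methoxyphenol
Product: 14 4-bromo-3-methoxyphenyl N-isopropylcarbamate
Conditions: i-PrNCO, Et3N (cat.), CH2Cl2, rt
Reagents that add atoms: isopropyl isocyanate, CC(C)N=C=O
Why: Base-catalysed addition of the phenol to the isocyanate gives the N-isopropyl carbamate, a strong ortho-directing group that can later be removed with mild base.

Step 9
Reactants: 14 4-bromo-3-methoxyphenyl N-isopropylcarbamate
Product: 18 4-bromo-3-methoxy-2-(trimethylsilyl)phenyl N-isopropylcarbamate, via N-silyl carbamate 15 (not isolated), via aryllithium 16 (not isolated), via N-silyl C-silyl carbamate 17 (not isolated)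
Conditions: TBSOTf, TMEDA, Et2O, 0 °C to rt; LiN(i-Pr)2, THF, −78 °C; Me3SiCl, −78 °C to rt; aq NaHSO4
Reagents that add atoms: chlorotrimethylsilane, C[Si](C)(C)Cl
Why: Directed ortho-metalation, in which the carbamate (N-silylated in the flask) and the methoxy group together direct lithium diisopropylamide to the carbon between the two oxygens; this amide base deprotonates but does not exchange the aryl bromide, Me3SiCl traps the aryllithium, and acidic work-up strips the N-silyl group.

Step 10
Reactants: 18 4-bromo-3-methoxy-2-(trimethylsilyl)phenyl N-isopropylcarbamate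
Product: 20 4-bromo-3-methoxy-2-(trimethylsilyl)phenyl trifluoromethanesulfonate, via 4-bromo-3-methoxy-2-(trimethylsilyl)phenol 19 (not isolated)
Conditions: Et2NH, DBU, MeCN, 40 °C; then PhNTf2, rt
Reagents that add atoms: N-phenylbis(trifluoromethanesulfonimide), O=S(=O)(N(c1ccccc1)S(=O)(=O)C(F)(F)F)C(F)(F)F
Why: E1cB decarbamoylation (DBU removes the N–H proton, isopropyl isocyanate is expelled and captured by Et2NH) frees the hindered phenoxide, which PhNTf2 triflates in the same flask under conditions mild enough for the aryl–silicon and aryl–bromine bonds.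

Step 11
Reactants: 20 4-bromo-3-methoxy-2-(trimethylsilyl)phenyl trifluoromethanesulfonate; 12 9-[4,5-dimethoxy-2-(4,4,5,5-tetramethyl-1,3,2-dioxaborolan-2-yl)phenyl]-1-(2,6-dimethoxyphenyl)nonan-1-one
Product: 21 4-{2-[9-(2,6-dimethoxyphenyl)-9-oxononyl]-4,5-dimethoxyphenyl}-3-methoxy-2-(trimethylsilyl)phenyl trifluoromethanesulfonate
Conditions: Pd(OAc)2 (cat.), SPhos, K3PO4, toluene/H2O (10:1), 70 °C
Reagents that add atoms: none
Why: Suzuki–Miyaura coupling, in which zerovalent palladium bearing one bulky phosphine in a non-polar solvent inserts into the C–Br bond much faster than into the triflate shielded by its ortho trimethylsilyl group, while the fluoride-free phosphate base should leave the silyl triflate intact.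

Step 12
Reactants: 21 4-{2-[9-(2,6-dimethoxyphenyl)-9-oxononyl]-4,5-dimethoxyphenyl}-3-methoxy-2-(trimethylsilyl)phenyl trifluoromethanesulfonate; 6 9-(3,4-dimethoxyphenyl)nonanoic acid
Product: 24 1-(2,6-dimethoxyphenyl)-9-(2-{3-[9-(3,4-dimethoxyphenyl)nonanoyl]-4-hydroxy-2-methoxyphenyl}-4,5-dimethoxyphenyl)nonan-1-one, via caesium 9-(3,4-dimethoxyphenyl)nonanoate 22 (not isolated), via ring C aryne 23 (not isolated)
Conditions: 6 (1.5 equiv), Cs2CO3 (0.75 equiv), MeOH, rt, evaporate and dry; then 21 (1 equiv), CsF (3 equiv), THF, 125 °C, sealed tube; dilute aq HCl work-up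
Reagents that add atoms: none
Why: Fluoride attacks the trimethylsilyl group of 21 and triflate leaves from the neighbouring carbon, releasing aryne 23 across C6 and C1 of ring C; carboxylate 22 adds through oxygen to C6, and the C1 aryl anion attacks the ester carbonyl by a 4-exo-trig closure to a transient four-membered alkoxide that opens to the ketone phenoxide, an anionic 1,3 acyl shift from oxygen to carbon of the Fries type. The closest known reaction type is the CsF-mediated insertion of arynes, 3-methoxybenzyne among them, into the C–O bond of carboxylic acids to give ortho-hydroxyaryl ketones. No ring persists and no stereocentre is formed. The step needs regioselective addition, and the C2 methoxy group secures it: its inductive pull distorts the aryne so that the nucleophile attacks the remote carbon C6 and negative charge builds at C1 beside the methoxy-bearing carbon. Acyl transfer is favoured over protonation to the aryl ester by using the preformed, dried caesium salt with no free acid, and its slight excess should keep the product phenoxide from adding to a second aryne. The hindered ring A ketone and the aryl methyl ethers are expected to be inert to CsF.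

Step 13
Reactants: 24 1-(2,6-dimethoxyphenyl)-9-(2-{3-[9-(3,4-dimethoxyphenyl)nonanoyl]-4-hydroxy-2-methoxyphenyl}-4,5-dimethoxyphenyl)nonan-1-one
Product: 25 giganteone A
Conditions: BBr3 (large excess), CH2Cl2, −78 °C to rt; then MeOH/H2O
Reagents that add atoms: none
Why: Lewis acid ether cleavage, in which BBr3 complexes each aryl methyl ether and bromide removes the methyl group, the ethers ortho to a carbonyl cleaving fastest through chelation, so all seven should fall to give the octaphenol after hydrolysis.

**Compound list**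

1 | azelaic acid monomethyl ester | COC(=O)CCCCCCCC(=O)O | starting material
2 | veratrole | COc1ccccc1OC | starting material
3 | methyl 9-chloro-9-oxononanoate | COC(=O)CCCCCCCC(=O)Cl | intermediate
4 | methyl 9-(3,4-dimethoxyphenyl)-9-oxononanoate | COC(=O)CCCCCCCC(=O)c1ccc(OC)c(OC)c1 | intermediate
5 | methyl 9-(3,4-dimethoxyphenyl)nonanoate | COC(=O)CCCCCCCCc1ccc(OC)c(OC)c1 | intermediate
6 | 9-(3,4-dimethoxyphenyl)nonanoic acid | OC(=O)CCCCCCCCc1ccc(OC)c(OC)c1 | intermediate
7 | methyl 9-(2-bromo-4,5-dimethoxyphenyl)nonanoate | COC(=O)CCCCCCCCc1cc(OC)c(OC)cc1Br | intermediate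
8 | 9-(2-bromo-4,5-dimethoxyphenyl)-N-methoxy-N-methylnonanamide | CON(C)C(=O)CCCCCCCCc1cc(OC)c(OC)cc1Br | intermediate
9 | 1,3-dimethoxybenzene | COc1cccc(OC)c1 | starting material
10 | 2,6-dimethoxyphenyllithium | COc1cccc(OC)c1[Li] | intermediate
11 | 9-(2-bromo-4,5-dimethoxyphenyl)-1-(2,6-dimethoxyphenyl)nonan-1-one | COc1cccc(OC)c1C(=O)CCCCCCCCc1cc(OC)c(OC)cc1Br | intermediate
12 | 9-[4,5-dimethoxy-2-(4,4,5,5-tetramethyl-1,3,2-dioxaborolan-2-yl)phenyl]-1-(2,6-dimethoxyphenyl)nonan-1-one | COc1cccc(OC)c1C(=O)CCCCCCCCc1cc(OC)c(OC)cc1B1OC(C)(C)C(C)(C)O1 | intermediate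
13 | 4-bromo-3-methoxyphenol | COc1cc(O)ccc1Br | starting material
14 | 4-bromo-3-methoxyphenyl N-isopropylcarbamate | COc1cc(OC(=O)NC(C)C)ccc1Br | intermediate
15 | 4-bromo-3-methoxyphenyl N-(tert-butyldimethylsilyl)-N-isopropylcarbamate | COc1cc(OC(=O)N(C(C)C)[Si](C)(C)C(C)(C)C)ccc1Br | intermediate
16 | 4-bromo-2-lithio-3-methoxyphenyl N-(tert-butyldimethylsilyl)-N-isopropylcarbamate | COc1c(Br)ccc(OC(=O)N(C(C)C)[Si](C)(C)C(C)(C)C)c1[Li] | intermediate
17 | 4-bromo-3-methoxy-2-(trimethylsilyl)phenyl N-(tert-butyldimethylsilyl)-N-isopropylcarbamate | COc1c(Br)ccc(OC(=O)N(C(C)C)[Si](C)(C)C(C)(C)C)c1[Si](C)(C)C | intermediate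
18 | 4-bromo-3-methoxy-2-(trimethylsilyl)phenyl N-isopropylcarbamate | COc1c(Br)ccc(OC(=O)NC(C)C)c1[Si](C)(C)C | intermediate
19 | 4-bromo-3-methoxy-2-(trimethylsilyl)phenol | COc1c(Br)ccc(O)c1[Si](C)(C)C | intermediate
20 | 4-bromo-3-methoxy-2-(trimethylsilyl)phenyl trifluoromethanesulfonate | COc1c(Br)ccc(OS(=O)(=O)C(F)(F)F)c1[Si](C)(C)C | intermediate
21 | 4-{2-[9-(2,6-dimethoxyphenyl)-9-oxononyl]-4,5-dimethoxyphenyl}-3-methoxy-2-(trimethylsilyl)phenyl trifluoromethanesulfonate (ring C silyl triflate carrying rings B and A) | COc1cccc(OC)c1C(=O)CCCCCCCCc1cc(OC)c(OC)cc1-c1ccc(OS(=O)(=O)C(F)(F)F)c([Si](C)(C)C)c1OC | intermediate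
22 | caesium 9-(3,4-dimethoxyphenyl)nonanoate | [Cs+].[O-]C(=O)CCCCCCCCc1ccc(OC)c(OC)c1 | intermediate
23 | ring C aryne: 9-[2-(2-methoxycyclohexa-1,5-dien-3-yn-1-yl)-4,5-dimethoxyphenyl]-1-(2,6-dimethoxyphenyl)nonan-1-one | COc1cccc(OC)c1C(=O)CCCCCCCCc1cc(OC)c(OC)cc1C1=C(OC)C#CC=C1 | intermediate
24 | 1-(2,6-dimethoxyphenyl)-9-(2-{3-[9-(3,4-dimethoxyphenyl)nonanoyl]-4-hydroxy-2-methoxyphenyl}-4,5-dimethoxyphenyl)nonan-1-one (giganteone A heptamethyl ether, ring C C6 phenol free) | COc1cccc(OC)c1C(=O)CCCCCCCCc1cc(OC)c(OC)cc1-c1ccc(O)c(C(=O)CCCCCCCCc2ccc(OC)c(OC)c2)c1OC | intermediate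
25 | giganteone A, 1-(2,6-dihydroxyphenyl)-9-(2-{3-[9-(3,4-dihydroxyphenyl)nonanoyl]-2,4-dihydroxyphenyl}-4,5-dihydroxyphenyl)nonan-1-one | O=C(CCCCCCCCc1cc(O)c(O)cc1-c1ccc(O)c(C(=O)CCCCCCCCc2ccc(O)c(O)c2)c1O)c1c(O)cccc1O | target

**Step count and risks**

Total step count: 13. Longest linear sequence: 9 steps (steps 1, 2, 4, 5, 6, 7, 11, 12, 13).

The three steps most likely to fail:

Step 12. The aryl anion formed after carboxylate addition may be protonated before the acyl group shifts, which would stop at simple O-arylation. The product phenoxide may also add to a second aryne, or the carboxylate may add with imperfect regiocontrol. The fallback installs the same C1 acyl group by directed ortho-metalation instead of aryne chemistry; it sets out from 14 and 6 and returns to the route at 24. Acid 6 would be converted with 1,1'-carbonyldiimidazole and N,O-dimethylhydroxylamine hydrochloride into 9-(3,4-dimethoxyphenyl)-N-methoxy-N-methylnonanamide F1. Carbamate 14 would be N-silylated and lithiated exactly as in step 9 to give aryllithium 16, which would be acylated with F1 at −78 °C to give 4-bromo-2-[9-(3,4-dimethoxyphenyl)nonanoyl]-3-methoxyphenyl N-(tert-butyldimethylsilyl)-N-isopropylcarbamate F2, not isolated. Acidic work-up would strip the N-silyl group to give 4-bromo-2-[9-(3,4-dimethoxyphenyl)nonanoyl]-3-methoxyphenyl N-isopropylcarbamate F3. Et2NH and DBU in MeCN would remove the carbamate to give 1-(3-bromo-6-hydroxy-2-methoxyphenyl)-9-(3,4-dimethoxyphenyl)nonan-1-one F4. Suzuki–Miyaura coupling of F4 with boronate 12 (Pd(OAc)2, SPhos, K3PO4, toluene/H2O) would then give 24.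

Step 11. Palladium may insert into the C–OTf bond as well as the C–Br bond. The basic aqueous medium may also attack silicon and release the aryne early, or transmetalation at the two ortho-substituted partners may be slow enough for the boronate to protodeborylate. The fallback makes the biaryl bond before the triflate exists; it sets out from 18 and 12 and returns at 21. Coupling of 18 with 12 under the same palladium conditions would give 4-{2-[9-(2,6-dimethoxyphenyl)-9-oxononyl]-4,5-dimethoxyphenyl}-3-methoxy-2-(trimethylsilyl)phenyl N-isopropylcarbamate F5. Any carbamate lost to the base would only anticipate the next operation. Et2NH and DBU in MeCN would complete the conversion to 1-(2,6-dimethoxyphenyl)-9-{2-[4-hydroxy-2-methoxy-3-(trimethylsilyl)phenyl]-4,5-dimethoxyphenyl}nonan-1-one F6, which PhNTf2 would triflate in the same flask to give 21.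

Step 9. Deprotonation of the N-silylated carbamate by the amide base may be incomplete. Metalation next to bromine, followed by bromine migration or elimination, may compete, and any carbamate that escaped N-silylation would collapse by E1cB. The fallback changes the directing group to one that needs no nitrogen protection and traps the aryllithium as it forms; it sets out from 13 and returns at 19, which is then isolated and triflated with PhNTf2 and DBU as in the second stage of step 10. Phenol 13 would be carbamoylated with diethylcarbamoyl chloride and K2CO3 in MeCN to give 4-bromo-3-methoxyphenyl N,N-diethylcarbamate F7. Lithium diisopropylamide would be added to F7 and Me3SiCl together in THF at −78 °C (in situ quench) to give 4-bromo-3-methoxy-2-(trimethylsilyl)phenyl N,N-diethylcarbamate F8. Reductive cleavage of the carbamate with Cp2Zr(H)Cl in THF at rt, which tolerates the aryl bromide and the aryl silane, would give phenol 19.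

**Further compounds**

F1 | step 12 | 9-(3,4-dimethoxyphenyl)-N-methoxy-N-methylnonanamide | CON(C)C(=O)CCCCCCCCc1ccc(OC)c(OC)c1
F2 | step 12 | 4-bromo-2-[9-(3,4-dimethoxyphenyl)nonanoyl]-3-methoxyphenyl N-(tert-butyldimethylsilyl)-N-isopropylcarbamate | COc1c(Br)ccc(OC(=O)N(C(C)C)[Si](C)(C)C(C)(C)C)c1C(=O)CCCCCCCCc1ccc(OC)c(OC)c1
F3 | step 12 | 4-bromo-2-[9-(3,4-dimethoxyphenyl)nonanoyl]-3-methoxyphenyl N-isopropylcarbamate | COc1c(Br)ccc(OC(=O)NC(C)C)c1C(=O)CCCCCCCCc1ccc(OC)c(OC)c1
F4 | step 12 | 1-(3-bromo-6-hydroxy-2-methoxyphenyl)-9-(3,4-dimethoxyphenyl)nonan-1-one | COc1c(Br)ccc(O)c1C(=O)CCCCCCCCc1ccc(OC)c(OC)c1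
F5 | step 11 | 4-{2-[9-(2,6-dimethoxyphenyl)-9-oxononyl]-4,5-dimethoxyphenyl}-3-methoxy-2-(trimethylsilyl)phenyl N-isopropylcarbamate | COc1cccc(OC)c1C(=O)CCCCCCCCc1cc(OC)c(OC)cc1-c1ccc(OC(=O)NC(C)C)c([Si](C)(C)C)c1OC
F6 | step 11 | 1-(2,6-dimethoxyphenyl)-9-{2-[4-hydroxy-2-methoxy-3-(trimethylsilyl)phenyl]-4,5-dimethoxyphenyl}nonan-1-one | COc1cccc(OC)c1C(=O)CCCCCCCCc1cc(OC)c(OC)cc1-c1ccc(O)c([Si](C)(C)C)c1OC
F7 | step 9 | 4-bromo-3-methoxyphenyl N,N-diethylcarbamate | CCN(CC)C(=O)Oc1ccc(Br)c(OC)c1
F8 | step 9 | 4-bromo-3-methoxy-2-(trimethylsilyl)phenyl N,N-diethylcarbamate | CCN(CC)C(=O)Oc1ccc(Br)c(OC)c1[Si](C)(C)C
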